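(The readings come from a simulation with made-up constants.)

The vessel is closed and stirred, and elm and ash hold the same charge; elm runs 10 d, ash 2.5 d.

| setting | Friday's | elm | ash |
|---|---|---|---|
| free monomer | 0.80 M | 0.80 M | 0.80 M |
| transfer agent | 8 mM | 8.00 mM | 8.00 mM |
| initiator | 5.1 mM | 3.4 mM | 3.4 mM |
| impurity | 3.5 mM | 3.5 mM | 3.5 mM |
| remark | run made earlier |  |  |
| time |  | 10 d | 2.5 d |

- Friday's (time / h: monomer in chains / %, free monomer / %): 4.00: 4, 94; 8.00: 14, 86; 20.0: 26, 73; 50.0: 49, 55

(each reading ± 2 percentage points)

- which of the two ends with the longer chains by the average number of monomer units in a chain (chains begun, living or dead) ("neither" if they lie within 10%) (elm / ash / neither)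
- average number of monomer units in a chain (chains begun, living or dead) at the end, elm
- average number of monomer units in a chain (chains begun, living or dead) at the end, ash

I turn the question round: for lengths within 10%, growth must be nearly over when ash stops. If a living end adds free monomer, uptake is pseudo-first-order in free monomer, and the slope of the logarithm of charged over remaining free monomer tracks the living ends. Friday's free monomer readings give a slope of 0.0157 h⁻¹ up to 20.0 h and 0.00944 h⁻¹ after it. As a reading, with its scatter, that makes the time in which living ends halve 33.9 h. I assume the same half-life here and that chains begin early. Then 29.3% of the living ends still stand when ash stops, more than the 9.09% a tie requires. The logarithmic uptake of elm over ash comes to 1.40, so I commit to elm. I give no length, since Friday's run shows no number of chains.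

The forecast says elm, with 600 for elm (range 200 to 850) and 350 for ash (110 to 520): “Elm is longer in either case”.

The flask gives elm, with 301 for elm and 199 for ash.

    free monomer + initiator → living end + monomer in chains (k = 2.70 × 10⁻⁴ M⁻¹ s⁻¹)
    free monomer + living end → monomer in chains + living end, rate k2*[living end]*[free monomer] (k = 0.00210 M⁻¹ s⁻¹)
    living end + transfer agent → dead chain (kL = 5.30 × 10⁻⁴ M⁻¹ s⁻¹)
    initiator + impurity → spent initiator (k = 0.150 M⁻¹ s⁻¹)

At elm's charges, the initiator's half-life against impurity is 0.37 h, shorter than the 2.0 d of a living end against transfer agent in elm at 1.57 d. Chains begun, living plus dead, come to 1.31 mM in elm and 1.31 mM in ash, so the lengths stand as monomer in chains, 49.2% to 32.5%. For ash left to 25.0 d, my half-life reading of 33.9 h leaves <0.001% of the living ends, less than the 9.09% of a tie, and the flask gives 311 for ash there and 311 for elm at 100 d.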